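I was to read two flasks at 4.0 min, midnight at 5 °C and dusk at 25 °C, and I wanted one number that would tell me how far each had gone by then.

- midnight: starting material 0.10 M; salt in the second phase 0.200 M; protic impurity 0.0300 M; spent carrier 15 mM; temperature 5 °C; time 4.0 min; volume of the second phase over the first 0.25
- dusk: starting material 0.10 M; salt in the second phase 0.200 M; protic impurity 0.0300 M; spent carrier 15 mM; temperature 25 °C; time 4.0 min; volume of the second phase over the first 0.25

    spent carrier + salt in the second phase ⇌ fresh carrier + spent salt in the second phase (K1 = 0.65, k1 = 0.29 M⁻¹ s⁻¹, Ea1 = 45.0 kJ mol⁻¹, ΔH1 = −44.0 kJ mol⁻¹)
    starting material + fresh carrier → target + spent carrier (k2 = 0.70 M⁻¹ s⁻¹, Ea2 = 41.0 kJ mol⁻¹)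
    starting material + protic impurity → quenched substrate (k3 = 0.56 M⁻¹ s⁻¹, Ea3 = 44.0 kJ mol⁻¹)
    target + fresh carrier ⇌ isomer of the product + fresh carrier, rate k4*[target]*[fresh carrier] forward; the back reaction follows from the equilibrium constant (K4 = 0.10, k4 = 1.5 M⁻¹ s⁻¹, Ea4 = 42.0 kJ mol⁻¹, ΔH4 = −16.0 kJ mol⁻¹)
    (constants at 5 °C)

- in the second phase: salt in the second phase, spent salt in the second phase; everything else is in the first
- charges count per volume of the first phase; a concentration in a rate is the amount of a species over the volume of its own phase; every rate counts per litre of the first phase
- at 5 °C the constants are as listed, elsewhere as the activation energies and enthalpies make them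

* which of the two there is more of at the end, midnight (isomer of the product / target)
* which of the two there is more of at the end, dusk (isomer of the product / target)
* amount of target at the end, in percent of the starting material charged, midnight
* amount of target at the end, in percent of the starting material charged, dusk

At midnight the forward exchange of step 1 has a half-life of 3.0 s, its way back not counted, and the fresh carrier in step 2 has one of 0.17 min, each with the other concentrations as charged. Since the exchange time is shorter, I took the exchange as balanced and reckoned with the share of carrier it leaves fresh, much as dormant and active chain ends share one stock.

Salt and spent salt sit in the same phase, so its volume cancels from their ratio. I counted the impurity's charge as lost and set the spent salt equal to the starting material left to react, which made the ratio 1.86 at the end of reaction. With the exchange constant, 0.65 at midnight and 0.181 at dusk, the fresh share came to 54.7 % and 25.2 %.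

The rate constant of step 2 is 0.70 M⁻¹ s⁻¹ at midnight and 2.30 M⁻¹ s⁻¹ at dusk, and multiplying it by the fresh share, the carrier charge and the time gave 1.38 at midnight and 2.09 at dusk. This number is the count of pseudo-first-order lifetimes of the starting material that fit into the run. From midnight to dusk the rate constant grew by a factor 3.29 but the fresh share shrank, so the count is larger at dusk by a factor of just 1.51. Of what the impurity leaves, the fraction surviving is the exponential of minus the count, 25.2 % at midnight and 12.4 % at dusk.

One number was not enough. At midnight the impurity's first-order constant on the starting material, 1.01 min⁻¹, is larger than the fresh carrier's 0.345 min⁻¹, so I capped the product at 70.0 % of the charge. Step 4 relaxes on the same fresh carrier faster than step 2 consumes starting material, so I took target as balanced against its isomer and divided the product by one plus the constant of step 4, which is 0.10 at midnight and 0.0629 at dusk. My reckoning gave 47.6 % of target at midnight and 57.7 % at dusk, with target ahead of its isomer in both flasks.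

The forecast named target at midnight and target at dusk, with 51 % and 62 %, which stand higher than my figures, and it spoke of “a rate limited by the fresh carrier”.

Midnight gave 51.5 % of target against 5.09 % of isomer, and dusk gave 61.6 % against 3.86 %, so the forecast stood. To overturn it, the dusk target has moved by 6 points at 0.0220 M or 0.0377 M of protic impurity. The 13.7 % of starting material left at midnight reads as 1.63 lifetimes, beside my 1.38. For the neighbour of midnight charged with 0.060 M of starting material, the count is 1.98, which leaves 6.89 % unreacted, and that flask held 5.8 %.

The numbers belong to no real substance.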